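3 questions stand on two flasks, dusk and summer, and what to watch in both is how long reagent lasts once substrate has gone.

| flask | substrate | reagent | temperature | remark | time |
|---|---|---|---|---|---|
| east | 14 mM | 13 mM (in portions, 2) | −35 °C | run made earlier; portions every 20 h |  |
| north-east | 14 mM | 50 mM (in portions, 2) | −24 °C | run made earlier; portions every 20 h |  |
| dusk | 14 mM | 25.2 mM (in portions, 2) |  | at −20 °C throughout; the portions of reagent follow each other after 20 h, the first at the start | 50 d |
| summer | 14 mM | 25.2 mM (in portions, 2) |  | at −40 °C until 2.5 d, from then on at −20 °C; the portions of reagent follow each other after 20 h, the first at the start | 12 d |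

| run | time / d | tetra adduct / % | substrate / % |
|---|---|---|---|
| east | 1.04 | 0.9 | 51.4 |
| east | 3.00 | 1.3 | 20.2 |
| east | 5.00 | 0 | 16.7 |
| east | 8.00 | 1.2 | 14.1 |
| east | 12.0 | 0.8 | 13.6 |
| east | 15.0 | 1.9 | 12.1 |
| north-east | 0.625 | 2.0 | 1.7 |
| north-east | 1.04 | 11.9 | 0.1 |
| north-east | 1.25 | 19.3 | 0 |
| north-east | 2.50 | 49.8 | 0 |
| north-east | 4.00 | 63.2 | 2.0 |
| north-east | 6.00 | 72.0 | 0 |

(scatter of a reading: 1 percentage point)

- which one finishes higher in amount of tetra adduct, in percent of the substrate charged ("neither" within 2 percentage points) (dusk / summer / neither)
- amount of tetra adduct at the end, in percent of the substrate charged, dusk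
- amount of tetra adduct at the end, in percent of the substrate charged, summer



We take each step as a bimolecular encounter, with a rate equal to k times two concentrations. North-east shows the order of events: at 0.625 d substrate reads 1.7% and tetra adduct 2.0%. So we read that substrate first takes one reagent to give a first product, and tetra adduct then costs 3 more reagent. Dusk and summer hold 0.800 equiv beyond that first one. If every bit of this excess ended in tetra adduct, the ceiling would be 26.7%. North-east's ceiling on the same reckoning is 85.7%, and it reads 72.0% at 6.00 d, a share of 0.840. That reading was still rising, higher than the 63.2% at 4.00 d, in a flask charged with more reagent than dusk or summer, so this is no finished share; taken over as it stands, it gives 22.4%, a rough estimate of our own for a finished flask.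

Whether summer finishes is a question of time. After substrate has gone, reagent is consumed by first product and by each later adduct, at k times reagent times that adduct. While the stock of these adducts changes slowly, the concentration that sets the order is reagent's own, so the decay is pseudo-first-order. In north-east the excess not yet in tetra adduct, in equiv of substrate, is the charged excess minus 3 times the tetra reading: 1.99 at 1.25 d and 1.08 at 2.50 d. As a reading, that gives a half-life of 1.41 d at −24 °C. We carry this excess half-life, the time in which the excess not yet in tetra adduct halves. Summer's warm stretch at −20 °C is hotter than north-east and holds less reagent, so using this value there unchanged is a rough count: with the stretch at −40 °C counted as nothing, summer's 9.50 d at −20 °C holds 6.74 such half-lives. That leaves 0.936% of the excess, worth 0.25 percentage points of tetra adduct against a margin of 2 points. We therefore expect neither flask to lead.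

The forecast says dusk, with 13% for dusk and 10% for summer, the latter “probably not quite finished”.

    substrate + reagent → first product + by-product (k = 3.67 M⁻¹ h⁻¹, Ea = 58.0 kJ mol⁻¹)
    reagent + first product → double product + by-product (k = 0.165 M⁻¹ h⁻¹, Ea = 51.0 kJ mol⁻¹)
    reagent + double product → tris adduct + by-product (k = 1.14 M⁻¹ h⁻¹, Ea = 47.0 kJ mol⁻¹)
    reagent + tris adduct → tetra adduct + by-product (k = 2.76 M⁻¹ h⁻¹, Ea = 56.0 kJ mol⁻¹)
    (constants at −40 °C)

Dusk ends at 20.6% and summer at 20.6%, so the answer is neither. Summer's reagent fell from 43.1% of its charge at 2.50 d to 1.76% at 6.00 d, on average a half-life of 0.758 d at −20 °C, shorter than the 1.41 d read for the excess in north-east at −24 °C. Dusk's slowest mode at 50.0 d has a half-life of 0.777 d, and summer's warm 9.50 d is 12.2 times that, with summer's reagent at 0.00836% of its charge at 12.0 d.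

(All runs are simulated with made-up constants, and the scatter is random.)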